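Retrosynthesis: remove three benzyl groups, trace (3R) back through the ketone to a cis-(3R,4R)-isoflavan-4-ol made from the racemic ketone, then cut ring C at O1–C8a and C4–C4a (together with O1–C2). This leaves a ring A aryne and a 2-arylacrylic acid.
Enabling feature: on ring A the ether oxygen O1 (on C8a) and the acyl carbon C4 (on C4a) sit on neighbouring carbons, and C4a is flanked by the C5 oxygen. This is the print of a 3-alkoxyaryne C4a≡C8a, which takes an O-nucleophile at C8a and leaves its carbanion at C4a.
Forward: ring A is dressed as the o-silylaryl triflate 9 (steps 1–5, through the symmetric phenol 5) and ring B as the acrylic acid 13 (steps 6–8). Step 9 joins them and builds ring C in one operation.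
Stereochemistry: C3 is deliberately racemic after step 9 and is set by catalyst control in a transfer hydrogenation with dynamic kinetic resolution (step 10). Base-free reoxidation and neutral hydrogenolysis keep it.

Key step: step 9

Assumption: 1 and 10 are taken as catalogue compounds, and CIP analysis of the given SMILES makes C3 of the target (R).

Step 1
Reactants: 1 methyl 3,5-dihydroxy-4-methoxybenzoate
Product: 2 methyl 3,5-bis(benzyloxy)-4-methoxybenzoate
Conditions: BnBr, K2CO3, DMF, 60 °C
Reagents that add atoms: benzyl bromide, BrCc1ccccc1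
Why: Williamson etherification of the two equivalent phenols, to which the ester and the methyl ether are inert.

Step 2
Reactants: 2 methyl 3,5-bis(benzyloxy)-4-methoxybenzoate
Product: 3 2-[3,5-bis(benzyloxy)-4-methoxyphenyl]propan-2-ol
Conditions: MeMgBr (excess), THF, 0 °C to rt; aq. NH4Cl
Reagents that add atoms: methylmagnesium bromide, C[Mg]Br
Why: Double Grignard addition to the ester gives the tertiary benzylic alcohol needed for the carbon-to-oxygen aryl shift, and the aryl ethers are not touched.

Step 3
Reactants: 3 2-[3,5-bis(benzyloxy)-4-methoxyphenyl]propan-2-ol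
Product: 5 3,5-bis(benzyloxy)-4-methoxyphenol, via cumyl-type hydroperoxide 4 (not isolated)
Conditions: H2O2 (50% aq., excess), p-TsOH·H2O (cat.), CH2Cl2/THF, 0 °C to rt
Reagents that add atoms: hydrogen peroxide, OO
Why: Benzylic hydroperoxide (Hock-type) rearrangement, in which acid exchanges OH for OOH, the electron-rich aryl group migrates from carbon to oxygen in preference to methyl, and the hemiketal falls apart to the phenol and acetone.

Step 4
Reactants: 5 3,5-bis(benzyloxy)-4-methoxyphenol
Product: 6 3,5-bis(benzyloxy)-2-bromo-4-methoxyphenol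
Conditions: NBS (1.0 equiv), CH2Cl2, -78 °C to 0 °C
Reagents that add atoms: N-bromosuccinimide, O=C1CCC(=O)N1Br
Why: Electrophilic aromatic bromination ortho to the free OH, where C2 and C6 of the symmetric phenol are equivalent and the para position is blocked, so only one monobromide is possible.

Step 5
Reactants: 6 3,5-bis(benzyloxy)-2-bromo-4-methoxyphenol
Product: 9 3,5-bis(benzyloxy)-4-methoxy-2-(trimethylsilyl)phenyl trifluoromethanesulfonate, via aryl silyl ether 7 (not isolated), via lithium silylphenolate 8 (not isolated)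
Conditions: HN(SiMe3)2, THF, reflux, then evaporate; n-BuLi, THF, -78 °C; Tf2O, -78 °C to rt
Reagents that add atoms: hexamethyldisilazane, C[Si](C)(C)N[Si](C)(C)C; trifluoromethanesulfonic anhydride, O=S(=O)(OS(=O)(=O)C(F)(F)F)C(F)(F)F
Why: O-silylation, Br/Li exchange, retro-Brook O-to-C silyl shift and triflation form the standard sequence to o-silylaryl triflates, and at -78 °C the exchange outruns deprotonation of the benzyl ethers.

Step 6
Reactants: 10 3-hydroxy-4,5-dimethoxybenzaldehyde
Product: 11 3-(benzyloxy)-4,5-dimethoxybenzaldehyde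
Conditions: BnBr, K2CO3, DMF, rt
Reagents that add atoms: benzyl bromide, BrCc1ccccc1
Why: Williamson etherification of the single phenol, which the aldehyde survives under carbonate base.

Step 7
Reactants: 11 3-(benzyloxy)-4,5-dimethoxybenzaldehyde
Product: 12 1-(benzyloxy)-5-ethynyl-2,3-dimethoxybenzene
Conditions: dimethyl (1-diazo-2-oxopropyl)phosphonate, K2CO3, MeOH, rt
Reagents that add atoms: dimethyl (1-diazo-2-oxopropyl)phosphonate, COP(=O)(OC)C(=[N+]=[N-])C(C)=O
Why: Ohira–Bestmann variant of the Seyferth–Gilbert homologation, which turns non-enolisable aryl aldehydes into terminal alkynes under mild base.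

Step 8
Reactants: 12 1-(benzyloxy)-5-ethynyl-2,3-dimethoxybenzene
Product: 13 2-[3-(benzyloxy)-4,5-dimethoxyphenyl]acrylic acid
Conditions: Pd(OAc)2 (cat.), 2-(diphenylphosphino)pyridine, MeSO3H (cat.), CO (30 bar), H2O, THF, 50 °C
Reagents that add atoms: carbon monoxide, [C-]#[O+]; water, O
Why: Palladium-catalysed Markovnikov hydroxycarbonylation of a terminal arylalkyne, in which the pyridylphosphine/acid catalyst places the carboxyl group on the internal carbon as in the known routes to 2-arylacrylic acids.

Step 9
Reactants: 9 3,5-bis(benzyloxy)-4-methoxy-2-(trimethylsilyl)phenyl trifluoromethanesulfonate; 13 2-[3-(benzyloxy)-4,5-dimethoxyphenyl]acrylic acid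
Product: 16 racemic 5,7-bis(benzyloxy)-3-[3-(benzyloxy)-4,5-dimethoxyphenyl]-6-methoxychroman-4-one, via aryne 14 (not isolated), via hydroxyaryl vinyl ketone 15 (not isolated)
Conditions: CsF (excess), THF, 125 °C, sealed tube, argon, 13 in slight excess
Reagents that add atoms: none
Why: Fluoride removes the silyl group of 9 and triflate leaves to give aryne 14 (C4a≡C8a); the caesium carboxylate of 13 adds through oxygen to C8a, the C4a carbanion attacks the neighbouring ester carbonyl (transient 4-exo-trig closure to a 2H-benzoxete hemiketal alkoxide), and collapse of that small ring moves the acyl group from O to C4a, so that O1–C8a and C4–C4a both exist in the phenoxide of 15. This phenoxide closes ring C by 6-endo-trig oxa-Michael addition to the 2-aryl enone (O1–C2), and the enolate is protonated to 16. The closest known reaction type is the CsF-mediated insertion of arynes into the C–O bond of carboxylic acids in hot THF, which with alpha,beta-unsaturated acids is an established annulation to chroman-4-ones. The regioselectivity needed (oxygen at C8a, acyl at C4a) is secured by the C5 benzyloxy group, since in 3-alkoxyarynes inductive polarisation and ring distortion send the nucleophile to the remote aryne carbon and place the carbanion next to the C–O bond. The chemoselectivity needed (acyl shift before the aryl anion captures a proton to give a plain aryl ester) is favoured by the poorly acidic solvent and the high temperature, and the slight excess of 13 leaves no aryne for the enolate of 16. C3 arises by uncontrolled protonation and is racemic on purpose, because it could not survive fluoride in any case, and it is set in step 10.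

Step 10
Reactants: 16 racemic 5,7-bis(benzyloxy)-3-[3-(benzyloxy)-4,5-dimethoxyphenyl]-6-methoxychroman-4-one
Product: 17 (3R,4R)-5,7-bis(benzyloxy)-3-[3-(benzyloxy)-4,5-dimethoxyphenyl]-6-methoxychroman-4-ol (cis)
Conditions: RuCl(p-cymene)[(R,R)-TsDPEN] (cat.), HCO2H/Et3N (5:2), EtOAc, 40 °C
Reagents that add atoms: none
Why: Noyori–Ikariya asymmetric transfer hydrogenation with dynamic kinetic resolution, in which Et3N keeps the C3 epimers of 16 in rapid equilibrium through the enol while the (R,R)-catalyst, by its usual arene CH–π preference, should create (4R) and reduce the (3R)-ketone faster by hydride delivery anti to the 3-aryl group, giving the configurationally stable cis-(3R,4R)-alcohol (the mirror-image catalyst is used if the sense proves opposite).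

Step 11
Reactants: 17 (3R,4R)-5,7-bis(benzyloxy)-3-[3-(benzyloxy)-4,5-dimethoxyphenyl]-6-methoxychroman-4-ol
Product: 18 (3R)-5,7-bis(benzyloxy)-3-[3-(benzyloxy)-4,5-dimethoxyphenyl]-6-methoxychroman-4-one
Conditions: Dess–Martin periodinane, CH2Cl2, 0 °C to rt; quick filtration through neutral silica
Reagents that add atoms: none
Why: Dess–Martin oxidation of the secondary benzylic alcohol in a base-free medium, so that C3, which takes no part in the reaction, should keep its (R) configuration.

Step 12
Reactants: 18 (3R)-5,7-bis(benzyloxy)-3-[3-(benzyloxy)-4,5-dimethoxyphenyl]-6-methoxychroman-4-one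
Product: 19 (3R)-5,7-dihydroxy-3-(3-hydroxy-4,5-dimethoxyphenyl)-6-methoxychroman-4-one (target)
Conditions: H2 (1 atm), Pd/C, EtOAc, rt
Reagents that add atoms: none
Why: Heterogeneous hydrogenolysis of the three benzyl aryl ethers under neutral conditions offers no base for enolisation at C3, and the electron-rich C4 ketone, hydrogen-bonded to the freed 5-OH, resists reduction.

Compound list
1 | methyl 3,5-dihydroxy-4-methoxybenzoate | COC(=O)c1cc(O)c(OC)c(O)c1 | starting material
2 | methyl 3,5-bis(benzyloxy)-4-methoxybenzoate | COC(=O)c1cc(OCc2ccccc2)c(OC)c(OCc2ccccc2)c1 | intermediate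
3 | 2-[3,5-bis(benzyloxy)-4-methoxyphenyl]propan-2-ol | CC(C)(O)c1cc(OCc2ccccc2)c(OC)c(OCc2ccccc2)c1 | intermediate
4 | 2-[3,5-bis(benzyloxy)-4-methoxyphenyl]propan-2-yl hydroperoxide | CC(C)(OO)c1cc(OCc2ccccc2)c(OC)c(OCc2ccccc2)c1 | intermediate
5 | 3,5-bis(benzyloxy)-4-methoxyphenol | Oc1cc(OCc2ccccc2)c(OC)c(OCc2ccccc2)c1 | intermediate
6 | 3,5-bis(benzyloxy)-2-bromo-4-methoxyphenol | Oc1cc(OCc2ccccc2)c(OC)c(OCc2ccccc2)c1Br | intermediate
7 | [3,5-bis(benzyloxy)-2-bromo-4-methoxyphenoxy]trimethylsilane | C[Si](C)(C)Oc1cc(OCc2ccccc2)c(OC)c(OCc2ccccc2)c1Br | intermediate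
8 | lithium 3,5-bis(benzyloxy)-4-methoxy-2-(trimethylsilyl)phenolate | [Li+].[O-]c1cc(OCc2ccccc2)c(OC)c(OCc2ccccc2)c1[Si](C)(C)C | intermediate
9 | 3,5-bis(benzyloxy)-4-methoxy-2-(trimethylsilyl)phenyl trifluoromethanesulfonate | C[Si](C)(C)c1c(OS(=O)(=O)C(F)(F)F)cc(OCc2ccccc2)c(OC)c1OCc1ccccc1 | intermediate
10 | 3-hydroxy-4,5-dimethoxybenzaldehyde | COc1cc(C=O)cc(O)c1OC | starting material
11 | 3-(benzyloxy)-4,5-dimethoxybenzaldehyde | COc1cc(C=O)cc(OCc2ccccc2)c1OC | intermediate
12 | 1-(benzyloxy)-5-ethynyl-2,3-dimethoxybenzene | COc1cc(C#C)cc(OCc2ccccc2)c1OC | intermediate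
13 | 2-[3-(benzyloxy)-4,5-dimethoxyphenyl]acrylic acid | COc1cc(C(=C)C(=O)O)cc(OCc2ccccc2)c1OC | intermediate
14 | 3,5-bis(benzyloxy)-4-methoxybenzyne | COC1=C(OCc2ccccc2)C#CC=C1OCc1ccccc1 | intermediate
15 | 1-[2,4-bis(benzyloxy)-6-hydroxy-3-methoxyphenyl]-2-[3-(benzyloxy)-4,5-dimethoxyphenyl]prop-2-en-1-one | COc1cc(C(=C)C(=O)c2c(O)cc(OCc3ccccc3)c(OC)c2OCc2ccccc2)cc(OCc2ccccc2)c1OC | intermediate
16 | racemic 5,7-bis(benzyloxy)-3-[3-(benzyloxy)-4,5-dimethoxyphenyl]-6-methoxychroman-4-one | COc1cc(C2COc3cc(OCc4ccccc4)c(OC)c(OCc4ccccc4)c3C2=O)cc(OCc2ccccc2)c1OC | intermediate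
17 | (3R,4R)-5,7-bis(benzyloxy)-3-[3-(benzyloxy)-4,5-dimethoxyphenyl]-6-methoxychroman-4-ol | COc1cc([C@@H]2COc3cc(OCc4ccccc4)c(OC)c(OCc4ccccc4)c3[C@@H]2O)cc(OCc2ccccc2)c1OC | intermediate
18 | (3R)-5,7-bis(benzyloxy)-3-[3-(benzyloxy)-4,5-dimethoxyphenyl]-6-methoxychroman-4-one | COc1cc([C@@H]2COc3cc(OCc4ccccc4)c(OC)c(OCc4ccccc4)c3C2=O)cc(OCc2ccccc2)c1OC | intermediate
19 | (3R)-5,7-dihydroxy-3-(3-hydroxy-4,5-dimethoxyphenyl)-6-methoxychroman-4-one | COc1cc([C@@H]2COc3cc(O)c(OC)c(O)c3C2=O)cc(O)c1OC | target

Total steps: 12. Longest linear sequence: 9 steps (steps 1–5 and 9–12).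

Steps most likely to fail

Step 9.
- Risk: the aryl anion may capture a proton before the acyl shift (plain O-arylation), the acrylic acid may oligomerise at the high temperature, or the product enolate may be arylated by surplus aryne.
- Fallback: it sets out from 6 and 11 and replaces the aryne by a skeletal rearrangement.
- Bromophenol 6 is deprotonated with NaH, subjected to Br/Li exchange with n-BuLi at -78 °C and acetylated with N-methoxy-N-methylacetamide to give 1-[2,4-bis(benzyloxy)-6-hydroxy-3-methoxyphenyl]ethanone F1.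
- Claisen–Schmidt condensation of this ketone with aldehyde 11 (KOH, EtOH) gives the (E)-chalcone F2.
- Oxidative 1,2-migration of the electron-rich ring B with thallium trinitrate, Tl(NO3)3, in MeOH/HC(OMe)3 gives the 2-aryl-3,3-dimethoxypropan-1-one F3.
- HCl in MeOH closes this acetal to the tri-O-benzyl isoflavone F4.
- Under the conditions of step 10 the transfer hydrogenation first saturates C2=C3 and then reduces the ketone with dynamic kinetic resolution, so the fallback comes back to the route at 17.

Step 10.
- Risk: hydride transfer to the doubly ortho-substituted, electron-rich ketone may be slow, or the catalyst may discriminate poorly between the two interconverting C3 epimers.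
- Fallback: it sets out from 16 and replaces reduction and reoxidation by an enantioselective protonation.
- The potassium enolate (KN(SiMe3)2, THF, -78 °C) is O-acylated with allyl chloroformate to give the allyl 2H-chromen-4-yl carbonate F5.
- Decarboxylative asymmetric protonation with Pd2(dba)3, t-BuPHOX and Meldrum's acid as proton donor then gives the ketone directly. The ligand enantiomer is chosen to give (R).
- The fallback comes back to the route at 18 and omits 17.

Step 12.
- Risk: the C3 configuration may erode by enolisation during a long contact with the catalyst, or the C4 carbonyl may be over-reduced.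
- Fallback: it sets out from 18 and uses a non-reductive cleavage without a metal surface. BCl3 with pentamethylbenzene as benzyl cation scavenger (CH2Cl2, -78 °C, short contact, cold methanol quench) removes the three benzyl groups while the methyl ethers persist at this temperature.
- The fallback comes back to the route at 19.

Further compounds
F1 | step 9 | 1-[2,4-bis(benzyloxy)-6-hydroxy-3-methoxyphenyl]ethanone | CC(=O)c1c(O)cc(OCc2ccccc2)c(OC)c1OCc1ccccc1
F2 | step 9 | (E)-1-[2,4-bis(benzyloxy)-6-hydroxy-3-methoxyphenyl]-3-[3-(benzyloxy)-4,5-dimethoxyphenyl]prop-2-en-1-one | COc1cc(/C=C/C(=O)c2c(O)cc(OCc3ccccc3)c(OC)c2OCc2ccccc2)cc(OCc2ccccc2)c1OC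
F3 | step 9 | 1-[2,4-bis(benzyloxy)-6-hydroxy-3-methoxyphenyl]-2-[3-(benzyloxy)-4,5-dimethoxyphenyl]-3,3-dimethoxypropan-1-one | COc1cc(C(C(OC)OC)C(=O)c2c(O)cc(OCc3ccccc3)c(OC)c2OCc2ccccc2)cc(OCc2ccccc2)c1OC
F4 | step 9 | 5,7-bis(benzyloxy)-3-[3-(benzyloxy)-4,5-dimethoxyphenyl]-6-methoxy-4H-chromen-4-one | COc1cc(-c2coc3cc(OCc4ccccc4)c(OC)c(OCc4ccccc4)c3c2=O)cc(OCc2ccccc2)c1OC
F5 | step 10 | allyl 5,7-bis(benzyloxy)-3-[3-(benzyloxy)-4,5-dimethoxyphenyl]-6-methoxy-2H-chromen-4-yl carbonate | C=CCOC(=O)OC1=C(c2cc(OC)c(OC)c(OCc3ccccc3)c2)COc2cc(OCc3ccccc3)c(OC)c(OCc3ccccc3)c21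
F0 | step 12 | none | none
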